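By the start step on its own, the initiator cannot put more than 2.00% of the free monomer into chains, since one initiator takes one free monomer.

free monomer 0.0020 M; transfer agent 0.0600 mM; capture agent 2.00 mM; initiator 40 µM (in portions, 2); time 30 min; the portions of initiator follow each other after 1.5 min, the first at the start

    free monomer → uncatalysed product (k1 = 0.0063 /s)
    living end + transfer agent → dead chain (k2 = 19 /M/s)
    free monomer + initiator → living end + monomer in chains (k3 = 300 /M/s)
    living end + capture agent → trapped intermediate (k4 = 650 /M/s)
    2 initiator → spent initiator (k5 = 350 /M/s)
    free monomer + living end → monomer in chains + living end, rate k6*[living end]*[free monomer] (k6 = 1400 /M/s)

- at 30 min, what has stopped the reaction, if anything has (forward and back rates have come level / no working catalyst is left / all of the free monomer has reacted / it is still moving)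
- conversion of free monomer at 30 min
- amount of monomer in chains at 30 min, in percent of the free monomer charged
- amount of uncatalysed product at 30 min, in percent of the free monomer charged

- a doubled species enters its step squared and goes two at a time
- the reaction counts as stopped when no species that holds the free monomer changes by six tenths of a point or more over the second half of the time
- run time (flask): 30 min

I count everything as a fraction of its charge. One thing looks wrong at once: with the whole initiator charge present, the start step halves the free monomer in 0.96 min, sooner than the uncatalysed step does in 1.8 min, and yet the start step has that small ceiling. The clash clears because the start step consumes initiator as it works, far sooner than the next portion comes. A portion lasts about 1.67 s at the full monomer charge, far less than the 1.5 min between portions. The start step outruns pairing, so nearly all of a portion starts living ends. Each portion is therefore a pulse worth 1.00% of the monomer charge.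

The zero of my scale is one monomer per initiator. A living end is captured faster than it transfers, so I set its growth rate against its capture rate. One plus that ratio at full charges comes to 3.15: this is the chain tally, the monomers in chains per initiator, a degree of polymerisation. By the second portion, the uncatalysed step alone leaves 0.567 of the free monomer, so the tally falls to 2.22. I commit to 5.38% in chains. By 30 min, far beyond the uncatalysed half-life, I reckon the free monomer down to 1.19 × 10⁻⁵ of its charge, which leaves 94.6% as uncatalysed product.

The forecast says all of the free monomer has reacted, with conversion 100%, 5.2% in chains and 94.8% uncatalysed product, its chain figure a little below mine. Its grounds: “each end adds only about two to three monomers”.

The flask gives all of the free monomer has reacted, with conversion >99.9%, 5.16% in chains and 94.8% uncatalysed product.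

Just before the second portion this flask holds 3.06% in chains, which is 3.06 monomers per initiator of the first portion, against my tally of 3.15. With all else held, the uncatalysed product of this flask has moved by 5 points once the initiator charge reaches 81.2 µM. The neighbour flask carries 160 µM of initiator, everything else held, so its pulses are 4.00% each, and the same tallies give 21.5%. The neighbour flask ends with 18.9% in chains and 81.1% as uncatalysed product.

(The numbers belong to no real substance; the flask was simulated.)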